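The ring-fusion bond C1–C5 is the disconnection on which everything rests. The five-membered ring (C1–C5) and the seven-membered ring (C1, C5–C10) are made together from a cis-fused decalin by a pinacol-type 1,2-shift of C1 from C6 to C5. The step exploits the array C4 tertiary carbinol, C5–H and C6 oxygen that flanks this shared bond, a β-hydroxy ketone retron. In one operation ring B contracts, ring A expands, C6 becomes a ketone and C5 is set with inversion, giving the trans fusion. The precursor is a decalin all-cis 4,5,6-triol with the C5 hydroxyl as mesylate, a C2 acetate and a C8 dioxolane, built from (S)-Wieland–Miescher ketone.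

Key step: step 8

Numbering (target numbers are kept for all intermediates): C1 is the quaternary ring-fusion carbon with the methyl group, C2 the acetoxy carbon, C3 a CH2, C4 the isopropyl carbinol, C5 the ring-fusion CH, C6 the aroyloxy carbon, C7 a CH2, C8 (methyl) and C9 the oxirane carbons, C10 a CH2. In the decalins ring A is C1, C6–C10 and ring B is C1–C6. β is the face of the C1 methyl. In the target the C2, C4 and C6 oxygens and the oxirane oxygen are all β and H-5 is α.

Remark on the chemistry: an oxirane fused at C4–C5 can never hold its C5–O bond anti to the C6–C1 ring bond (gauche to roughly perpendicular at best), and a Lewis acid would open it at the tertiary C4; a trans-fused decalin would put an axial C5 leaving group anti to the C6 oxygen (oxirane closure), and an equatorial one would give the cis-fused C5 epimer. The shift is therefore run on a secondary C5 mesylate of the cis-fused decalin (C6–OH cis to the C1 methyl), whose chair with the mesylate equatorial has C6–C1 anti-periplanar to C5–O and leads to the trans-fused product.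

Step 1
Reactants: 1 (S)-(+)-Wieland–Miescher ketone
Product: 2 hydroxy enone (C2β-OH, cis to the C1 methyl; C6=C7–C8=O enone kept)
Conditions: NaBH4 (0.3 equiv), EtOH, −10 °C
Reagents that add atoms: none
Why: Chemoselective borohydride reduction of the saturated ketone beside the less electrophilic enone, with hydride entering C2 from the α face opposite the angular methyl, so that the new C2 hydroxyl is β, the known outcome for this ketone.

Step 2
Reactants: 2 hydroxy enone
Product: 3 hydroxy ketal (C8 1,3-dioxolane, C5=C6 alkene, C2β-OH)
Conditions: HOCH2CH2OH, p-TsOH (cat.), benzene, reflux, Dean–Stark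
Reagents that add atoms: ethylene glycol OCCO
Why: Acid-catalysed ketalization of the enone carbonyl with removal of water, in which the dienol ether intermediate is protonated at C7 and the alkene settles at C5=C6 (deconjugative ketalization, as with 4-en-3-one steroids); no stereocenter is made.

Step 3
Reactants: 3 hydroxy ketal
Product: 4 acetoxy ketal (C2β-OAc)
Conditions: Ac2O, pyridine, DMAP (cat.), CH2Cl2, rt
Reagents that add atoms: acetic anhydride CC(=O)OC(C)=O
Why: DMAP-catalysed acylation of the secondary C2 hydroxyl with retention, which also masks it against oxidation in the next step.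

Step 4
Reactants: 4 acetoxy ketal
Product: 5 enone (C4 ketone conjugated with C5=C6; C2β-OAc, C8 dioxolane)
Conditions: Rh2(cap)4 (dirhodium tetracaprolactamate, 1 mol %), t-BuOOH (70% aq.), 1,2-dichloroethane, 40 °C
Reagents that add atoms: tert-butyl hydroperoxide CC(C)(C)OO
Why: Allylic C–H oxidation by the tert-butylperoxyl radical chain that the dirhodium caprolactamate sustains, at the ring B methylene C4 (the counterpart of the 7-position of 5-ene steroids) and not at C7, which is hindered and deactivated by the neighbouring ketal carbon; no stereocenter is made.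

Step 5
Reactants: 5 enone; 6 isopropylmagnesium chloride
Product: 7 tertiary allylic alcohol (C4β-OH, C4α-isopropyl, C5=C6)
Conditions: 6 (1.5 equiv), CeCl3 (anhydrous), THF, −78 °C; then 5, −78 → −40 °C; aq. NH4Cl
Reagents that add atoms: none
Why: 1,2-Addition of the weakly basic organocerium reagent (Imamoto conditions) to the enone carbonyl, faster at −78 °C than attack on the hindered acetate and free of conjugate addition because C6 is fully substituted, with axial entry from the α face opposite the angular methyl and the C2 acetoxy group (as in additions to 4-en-3-one steroids), which sets C4 with hydroxyl β and isopropyl α.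

Step 6
Reactants: 7 tertiary allylic alcohol
Product: 9 all-cis 4β,5β,6β-triol (cis-fused decalin), via osmate ester 8 (not isolated)
Conditions: OsO4 (1.05 equiv), TMEDA, CH2Cl2, −78 °C; then Na2SO3, THF/H2O, 60 °C
Reagents that add atoms: osmium tetroxide O=[Os](=O)(=O)=O
Why: Donohoe directed dihydroxylation, in which OsO4·TMEDA is held by a hydrogen bond to the C4 hydroxyl and adds suprafacially to C5=C6 on that same β face through the half-chair that has this hydroxyl pseudoaxial and the C1 methyl pseudoequatorial, so that C5–OH and C6–OH are set cis to the C4 hydroxyl and to the methyl (cis ring fusion), before sulfite releases the triol from the osmate ester.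

Step 7
Reactants: 9 all-cis triol
Product: 10 C5β-mesylate of the 4β,6β-diol (precursor of the key step, used crude)
Conditions: MsCl (1.2 equiv), Et3N, CH2Cl2, −20 °C
Reagents that add atoms: methanesulfonyl chloride CS(=O)(=O)Cl
Why: Sulfonylation through sulfene occurs only at the single secondary hydroxyl (C5), the two tertiary hydroxyls being unreactive at −20 °C, and leaves the C5–O bond and hence the configuration untouched.

Step 8
Reactants: 10 C5β-mesylate
Product: 11 trans-fused hydroazulenone (C6 ketone, free C4β carbinol, C2β-OAc, C8 dioxolane, H-5 α)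
Conditions: Et3Al (3 equiv), CH2Cl2, −78 → 0 °C; aq. potassium sodium tartrate
Reagents that add atoms: none
Why: Et3Al turns the syn-diaxial C4 and C6 hydroxyls into an aluminium diolate that holds ring B in the chair with the C1 methyl equatorial and the C5 mesylate equatorial, where the C6–C1 bond is anti-periplanar to C5–OMs; as the mesylate leaves with aluminium assistance, the C6 oxygen pushes and C1 moves from C6 to C5 in one concerted suprafacial 1,2-shift that ends in the C6 ketone. This is the organoaluminium-promoted pinacol-type rearrangement of 2-sulfonyloxy alcohols, the shift long used to turn decalin diol monosulfonates into hydroazulenones. Neither ring is closed end to end: the five-membered ring (C1–C5) arises by contraction of ring B and the seven-membered ring (C1, C5–C10) by expansion of ring A, both through the single migrating bond. C5 is the only new stereocenter and is set by inversion, C1 entering opposite the β mesylate so that H-5 ends α and the fusion is trans, while C1 migrates with retention and C4 keeps its configuration. The step needs C1 to migrate and not C3, C7 or the isopropyl group: in the chelated chair C7 and isopropyl are gauche to the leaving group, and of the two anti bonds (C6–C1 and C4–C3) the fully substituted C1 is by far the better migrating group than the C3 methylene, whereas an oxirane cannot form because both neighbouring oxygens are cis to the mesylate.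

Step 9
Reactants: 11 hydroazulenone
Product: 12 4β,6β-diol (C6β-OH, H-6 α; C8 dioxolane)
Conditions: Zn(BH4)2, Et2O, −30 °C
Reagents that add atoms: none
Why: Chelation-controlled borohydride reduction in which zinc ties the C4 alkoxide to the C6 carbonyl and hydride adds to the carbonyl face opposite the quaternary C1 (the face of H-5), so that the new C6 hydroxyl is β, cis to the C4 hydroxyl and the C1 methyl, while Zn(BH4)2 leaves the acetate and the ketal alone.

Step 10
Reactants: 12 diol ketal
Product: 13 β-hydroxy ketone (C8 ketone, C6β-OH, C4β-OH)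
Conditions: 1 M aq. HCl, THF, rt
Reagents that add atoms: water O
Why: Acid-catalysed hydrolysis of the dioxolane through its oxocarbenium ion, mild enough at room temperature to leave the β-hydroxy ketone (no dehydration), the tertiary carbinol and the acetate intact.

Step 11
Reactants: 13 β-hydroxy ketone
Product: 14 bis(trimethylsilyl) ether (C4-OSiMe3, C6-OSiMe3), used without chromatography
Conditions: N-(trimethylsilyl)imidazole, Me3SiCl (cat.), CH2Cl2, 40 °C
Reagents that add atoms: N-(trimethylsilyl)imidazole C[Si](C)(C)n1ccnc1
Why: Silylation of the secondary and the tertiary hydroxyl by the neutral silyl donor, which does not enolize the ketone, so that the next step needs only one equivalent of base and no alkoxide can attack the acetate or trigger a retro-aldol cleavage.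

Step 12
Reactants: 14 bis(trimethylsilyl) ether
Product: 16 C8–C9 enol triflate, via potassium enolate 15 (not isolated)
Conditions: KN(SiMe3)2 (1.1 equiv), THF, −78 °C; then PhNTf2, −78 → 0 °C
Reagents that add atoms: N-phenylbis(trifluoromethanesulfonimide) O=S(=O)(N(c1ccccc1)S(=O)(=O)C(F)(F)F)C(F)(F)F
Why: Kinetic enolization by the hindered amide at the open C9 methylene, away from the crowded C7 next to the silyloxy-bearing C6 (the usual distal deprotonation of β-silyloxy ketones), followed by O-sulfonylation of the enolate with PhNTf2, which fixes the double bond at C8=C9.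

Step 13
Reactants: 16 enol triflate
Product: 18 C8-methyl alkene diol (C8=C9, C6β-OH, C4β-OH), via methylated bis-silyl ether 17 (not isolated)
Conditions: MeZnCl (3 equiv), Pd(PPh3)4 (5 mol %), THF, 50 °C; then 1 M aq. HCl, THF, 0 °C
Reagents that add atoms: methylzinc chloride C[Zn]Cl
Why: Negishi cross-coupling (oxidative addition of the alkenyl triflate to zerovalent palladium, transmetallation from zinc, reductive elimination) puts the methyl group on C8 without moving the alkene, the acetate being inert to the organozinc, and the dilute acid that follows removes both trimethylsilyl ethers.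

Step 14
Reactants: 18 methyl alkene diol
Product: 19 8β,9β-epoxy diol
Conditions: VO(acac)2 (5 mol %), t-BuOOH (decane), CH2Cl2, 0 °C → rt
Reagents that add atoms: tert-butyl hydroperoxide CC(C)(C)OO
Why: Vanadium-catalysed hydroxyl-directed epoxidation (Sharpless–Michaelson type, here through the homoallylic C6 hydroxyl), in which the vanadate ester of that hydroxyl delivers the peroxide oxygen to the face of C8=C9 cis to it, setting C8 and C9 with the oxirane oxygen β.

Step 15
Reactants: 19 epoxy diol; 20 3,4-dimethoxybenzoyl chloride
Product: 21 target, C6 3,4-dimethoxybenzoate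
Conditions: 20 (1.5 equiv), DMAP, Et3N, CH2Cl2, rt
Reagents that add atoms: none
Why: DMAP-catalysed acylation by the acid chloride takes place at the only secondary hydroxyl (C6) with retention, the tertiary C4 hydroxyl being unreactive, and the amine-buffered medium spares the oxirane and the acetate.

Compound list
1 | (S)-(+)-Wieland–Miescher ketone, (8aS)-8a-methyl-3,4,8,8a-tetrahydronaphthalene-1,6(2H,7H)-dione | C[C@]12CCC(=O)C=C1CCCC2=O | starting material
2 | (4aS,5S)-5-hydroxy-4a-methyl-4,4a,5,6,7,8-hexahydronaphthalen-2(3H)-one (C2β-OH) | C[C@]12CCC(=O)C=C1CCC[C@@H]2O | intermediate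
3 | C8 ethylene ketal with C5=C6 alkene and C2β-OH | C[C@]12CCC3(OCCO3)CC1=CCC[C@@H]2O | intermediate
4 | C2β-acetate of 3 | C[C@]12CCC3(OCCO3)CC1=CCC[C@@H]2OC(C)=O | intermediate
5 | C4-oxo-5-ene (enone), C2β-OAc, C8 dioxolane | C[C@]12CCC3(OCCO3)CC1=CC(=O)C[C@@H]2OC(C)=O | intermediate
6 | isopropylmagnesium chloride | CC(C)[Mg]Cl | starting material
7 | C4β-hydroxy-C4α-isopropyl-5-ene, C2β-OAc, C8 dioxolane | C[C@]12CCC3(OCCO3)CC1=C[C@@](O)(C(C)C)C[C@@H]2OC(C)=O | intermediate
8 | cyclic 5β,6β-osmate ester of 9 with TMEDA on osmium | C[C@]12CCC3(OCCO3)C[C@@]1(O4)[C@H](O[Os]4(=O)=O)[C@@](O)(C(C)C)C[C@@H]2OC(C)=O.CN(C)CCN(C)C | intermediate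
9 | cis-fused decalin 4β,5β,6β-triol, C4α-isopropyl, C2β-OAc, C8 dioxolane | C[C@]12CCC3(OCCO3)C[C@@]1(O)[C@H](O)[C@@](O)(C(C)C)C[C@@H]2OC(C)=O | intermediate
10 | C5β-mesylate of 9 (4β,6β-diol free) | C[C@]12CCC3(OCCO3)C[C@@]1(O)[C@H](OS(C)(=O)=O)[C@@](O)(C(C)C)C[C@@H]2OC(C)=O | intermediate
11 | trans-fused hydroazulen-6-one, C4β-OH, C4α-isopropyl, C2β-OAc, C8 dioxolane, H-5 α | O=C2CC3(OCCO3)CC[C@]4(C)[C@@H](OC(C)=O)C[C@](O)(C(C)C)[C@@H]24 | intermediate
12 | 4β,6β-diol, C8 dioxolane | O[C@H]2CC4(OCCO4)CC[C@]3(C)[C@@H](OC(C)=O)C[C@](O)(C(C)C)[C@@H]23 | intermediate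
13 | C8 ketone, 4β,6β-diol | O[C@H]2CC(=O)CC[C@]3(C)[C@@H](OC(C)=O)C[C@](O)(C(C)C)[C@@H]23 | intermediate
14 | 4,6-bis(trimethylsilyl) ether of 13 | C[Si](C)(C)O[C@H]2CC(=O)CC[C@]3(C)[C@@H](OC(C)=O)C[C@](O[Si](C)(C)C)(C(C)C)[C@@H]23 | intermediate
15 | potassium C8–C9 enolate of 14 | C[Si](C)(C)O[C@H]2CC([O-])=CC[C@]3(C)[C@@H](OC(C)=O)C[C@](O[Si](C)(C)C)(C(C)C)[C@@H]23.[K+] | intermediate
16 | C8 enol triflate (C8=C9) | C[Si](C)(C)O[C@H]2CC(OS(=O)(=O)C(F)(F)F)=CC[C@]3(C)[C@@H](OC(C)=O)C[C@](O[Si](C)(C)C)(C(C)C)[C@@H]23 | intermediate
17 | C8-methyl-8-ene, 4,6-bis(trimethylsilyl) ether | C[Si](C)(C)O[C@H]2CC(C)=CC[C@]3(C)[C@@H](OC(C)=O)C[C@](O[Si](C)(C)C)(C(C)C)[C@@H]23 | intermediate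
18 | C8-methyl-8-ene-4β,6β-diol, C2β-OAc | O[C@H]2CC(C)=CC[C@]3(C)[C@@H](OC(C)=O)C[C@](O)(C(C)C)[C@@H]23 | intermediate
19 | 8β,9β-epoxy-4β,6β-diol, C2β-OAc | O[C@H]2C[C@@]3(C)O[C@H]3C[C@]3(C)[C@@H](OC(C)=O)C[C@](O)(C(C)C)[C@@H]23 | intermediate
20 | 3,4-dimethoxybenzoyl chloride | COc1ccc(C(Cl)=O)cc1OC | starting material
21 | target, (1S,2S,4S,5R,6S,8R,9S) in the numbering used here | COc1ccc(C(=O)O[C@H]2C[C@@]3(C)O[C@H]3C[C@]3(C)[C@@H](OC(C)=O)C[C@](O)(C(C)C)[C@@H]23)cc1OC | target

Total step count: 15. Longest linear sequence: 15 steps (1 to 21); 6 and 20 enter as bought reagents.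

Steps most likely to fail

1. Step 8. The wrong bond may migrate: the C3 methylene under the push of the C4 alkoxide, or C7 or isopropyl if the other chair reacts. The mesylate may also ionize without a shift. The fallback moves to the trans-fused series, where the chair is rigid and the C4 oxygen is capped, and corrects C5 afterwards. It sets out from 7. Et3SiOTf/2,6-lutidine should give the C4 triethylsilyl ether F1. Undirected OsO4 (cat.)/NMO dihydroxylation, anti to the silyloxy group and to the C1 methyl, should give the 5α,6α-diol F2. MsCl/Et3N should give the equatorial 5α-mesylate F3. Et3Al should then shift C1, the only anti bond with an alkoxide behind it, to give the cis-fused C5-epimeric ketone silyl ether F4. Bu4NF/AcOH should free the C5-epimeric hydroxy ketone F5. DBU should then equilibrate C5 through the C6 enol toward the trans-fused isomer, in which C6 is no longer cis to the isopropyl group; that preference is argued on steric grounds. The route is rejoined at 11.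

2. Step 6. Facial selectivity may be poor (osmylation anti to the hydroxyl on the α face, away from the angular methyl), and the hindered alkene may react slowly. The fallback replaces osmylation by a covalently directed epoxidation and an oxirane-to-carbonate conversion with retention. It sets out from 7. VO(acac)2/t-BuOOH should give the syn 5β,6β-epoxy alcohol F6. CO2 with Bu4NBr catalysis (10 bar, 80 °C) should convert the oxirane, by double inversion at C5, into the cis 5β,6β-cyclic carbonate F7. LiOH in aqueous THF at 0 °C should cleave the strained carbonate faster than the hindered acetate. The route is rejoined at 9.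

3. Step 5. The enone may be reduced or enolized in place of addition (hydride transfer from the secondary organometallic), the acetate may be attacked, or acetate may be lost by β-elimination from the enolate. The fallback brings in the three carbons as an sp2 nucleophile and saturates afterwards. It sets out from 5. 2-Propenylmagnesium bromide/CeCl3 at −78 °C should give the isopropenyl carbinol F8, with the same α-face entry. H2 with RhCl(PPh3)3 should reduce the 1,1-disubstituted alkene and leave the trisubstituted ring alkene. The route is rejoined at 7.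

Further compounds
F1 | step 8 | C4 triethylsilyl ether of 7 | C[C@]12CCC3(OCCO3)CC1=C[C@@](O[Si](CC)(CC)CC)(C(C)C)C[C@@H]2OC(C)=O
F2 | step 8 | trans-fused decalin 5α,6α-diol, C4β-OSiEt3 | C[C@]12CCC3(OCCO3)C[C@]1(O)[C@@H](O)[C@@](O[Si](CC)(CC)CC)(C(C)C)C[C@@H]2OC(C)=O
F3 | step 8 | 5α-mesylate of F2 | C[C@]12CCC3(OCCO3)C[C@]1(O)[C@@H](OS(C)(=O)=O)[C@@](O[Si](CC)(CC)CC)(C(C)C)C[C@@H]2OC(C)=O
F4 | step 8 | cis-fused C5 epimer of 11 as C4 triethylsilyl ether (H-5 β) | O=C2CC3(OCCO3)CC[C@]4(C)[C@@H](OC(C)=O)C[C@](O[Si](CC)(CC)CC)(C(C)C)[C@H]24
F5 | step 8 | cis-fused C5 epimer of 11, free C4 carbinol | O=C2CC3(OCCO3)CC[C@]4(C)[C@@H](OC(C)=O)C[C@](O)(C(C)C)[C@H]24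
F6 | step 6 | 5β,6β-epoxy-4β-ol derived from 7 | C[C@]12CCC3(OCCO3)C[C@]14O[C@@H]4[C@@](O)(C(C)C)C[C@@H]2OC(C)=O
F7 | step 6 | 5β,6β-cyclic carbonate of triol 9 | C[C@]12CCC3(OCCO3)C[C@@]1(O4)[C@H](OC4=O)[C@@](O)(C(C)C)C[C@@H]2OC(C)=O
F8 | step 5 | C4β-hydroxy-C4α-isopropenyl-5-ene, C2β-OAc, C8 dioxolane | C[C@]12CCC3(OCCO3)CC1=C[C@@](O)(C(C)=C)C[C@@H]2OC(C)=O
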